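## Structural features

Pakyonol is a macrocyclic bis(bibenzyl): four benzene rings, A to D, are tied into one 20-membered ring by two diaryl ether oxygens (ring A–O–ring B and ring C–O–ring D) and two ethano bridges (ring B–CH2CH2–ring C and ring D–CH2CH2–ring A). Ring A is 1,2,4-trisubstituted, with the methoxy group ortho to the ether oxygen and para to its bridge. Ring B is para-linked. Ring C is 1,2,4-trisubstituted, with the ether oxygen para to the bridge and a free hydroxyl next to it. Ring D is meta-linked (oxygen on D1, bridge on D3) and carries nothing else. The target has no stereocentre, so nothing has to be relayed; stereocentres that appear on the way are transient. The sensitive sites are the electron-rich ring C with its free phenol (oxidation, quinone methide formation at the para benzylic carbon), the four benzylic methylenes and, during the synthesis, every vinylogous ester stage of ring D. The difficulty is threefold: closing a 20-membered ring, forming the ring C–O–ring D ether although ring D has no group that activates it for aromatic substitution, and telling three phenolic oxygens apart. The feature that is exploited is the bare 1,3-pattern of ring D. D1–O and D3–CH2 are the footprints of C3 and C5 of a 5-substituted cyclohexane-1,3-dione whose second oxygen (on D5) is removed later. Ring D can therefore be carried as a 3-chlorocyclohex-2-enone, whose C3 is a vinylogous acid chloride carbon that a phenoxide attacks without metal.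

## Logic of the disconnections

30 ⇒ 29. The O–CH(CH3)2 bond on ring C is cut. A secondary alkyl ether survives hydrogenation, hydrides, alkoxide, acid chloride formation, fluoride and DDQ, and leaves exactly one other ring C oxygen to act as nucleophile. The demand on the forward step is that a Lewis acid cleaves the isopropyl ether and spares the methyl ether of ring A.

29 ⇒ 28 ⇒ 27 ⇒ 26. Ring D is taken back from the arene to a cyclohexenone: an oxygen is put back on D5 and four hydrogens are added. This turns an unactivated meta-alkyl aryl ether into a 3-aryloxycyclohex-2-enone, the product of a vinylogous acyl substitution. The forward demand is that the carbonyl oxygen is removed (reduction, dehydration, dehydrogenation) without ionising the ring C–O–C3 bond, so the sequence must stay anhydrous and non-acidic.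

26 ⇒ 25 (formed in the flask from 24). The bond between the ring C oxygen and C3 of ring D is cut. The macrocycle opens to a chain with one nucleophile and one electrophile. The forward step needs high dilution and a phenoxide that is set free only at that moment, which is why 25 is stored as its silyl ether 24.

24 ⇒ 23 ⇒ 21. The C–Cl bond goes back to the enol C–OH of a symmetric dione, so chlorination cannot give regioisomers, and the O–Si bond goes back to the phenol. The demand is that the phenol is masked while the chlorinating agent is present.

21 ⇒ 16 + 17 (through 18, 19 and 20). Ring D is cut at the bond between C4 and C5 (Michael addition) and at the bond between C2 and C3 (Claisen condensation), with an ester group added at C4. The ring is thereby reduced to an acyclic enone and a two-carbon malonate unit. The demand is a base sequence that tolerates a free phenol.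

16 ⇒ 14 + 15 and 14 ⇒ 13. The enone double bond is cut (Wittig), and the aldehyde is traced to an ester by a change of oxidation level. The demand is a hydride reduction that stops at the aldehyde.

13 ⇒ 12 ⇒ 5 + 10 (ylide 11). The ring B–ring C bridge is cut between its two carbons. This joins ring C to the ring A–O–ring B part convergently. The hydrogenation that saturates both alkenes also removes the benzyl group from the ring C oxygen para to the bridge, so the differentiation of the two ring C oxygens costs no step of its own. The demand is that 10 holds a single aldehyde.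

10 ⇒ 8 + 9 and 8 ⇒ 6 + 7. The bond between the ether oxygen and B1 is cut (aromatic substitution activated by the para formyl group), and before that the acrylate double bond on ring A. Olefination of 6 before the etherification ensures that the only aldehyde in 10 sits on ring B.

5 ⇒ 4 ⇒ 3 ⇒ 2 ⇒ 1. These are functional group changes on ring C. The two hydroxyls of 1 are told apart by acidity: the one para to the formyl group is benzylated first, the other is then isopropylated.

## Other disconnections considered

Alternative 1: The cut runs through ring A. The A3–A4 and A5–A6 bonds are opened, so that ring A is recognised as a cyclohexenone, A1 (a 4-substituted 6-aryloxycyclohex-2-enone, racemic diastereomers), made by Robinson annulation. In the forward sense the pyrrolidine enamine of the ring D aldehyde A2, 4-(3-bromophenyl)butanal, would add to the vinyl ketone A3, a 3-aryloxybut-3-en-2-one that already carries the protected ring B–ring C bibenzyl. The methyl ketone would then condense onto the aldehyde.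
- In its favour: the most substituted ring is built from acyclic pieces, and the ring A–O–ring B bond arises as an ordinary phenol alkylation when A3 is made. The annulation is bimolecular at normal concentration. The carbonyl oxygen of A1 ends as the methoxy oxygen, so nothing has to be deoxygenated. In redox economy this is better than the chosen plan, which must remove the oxygen of the ring D carbonyl.
- Against it here: A3 is a captodative enone, less electrophilic at its terminus and prone to polymerise. A1 must still be dehydrogenated to the phenol and methylated. Above all, the macrocycle is still open after the key step. The ring C–O–ring D bond would have to be closed between the unactivated bromide on ring D and the ring C phenol by an Ullmann-type macrocyclisation at high temperature, the least dependable operation in this family.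
- Comparison: in structure the two plans are equal, since each makes one benzene ring from a cyclohexenone. In mechanism the chosen plan couples ring construction to a metal-free closure at an activated carbon, whereas Alternative 1 leaves the closure to copper. In step economy Alternative 1 is expected to be longer: A2 and A3 need their own sequences, and aromatisation, methylation, desilylation, ring closure and debenzylation follow A1.

Alternative 2: The cut opens the B3–B4 and B5–B6 bonds, so that ring B and the macrocycle arise together. The precursor A5 carries a buta-1,3-dien-2-yl ether on the ring A oxygen and a terminal ynone on the ring C side chain. Heating at high dilution would give the intramolecular Diels–Alder adduct, and DDQ would dehydrogenate the cyclohexadiene to the macrocyclic aryl ketone A4.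
- In its favour: two C–C bonds, a benzene ring and the 20-membered ring would form in one thermal step without reagent. The para relation that ring B needs is the normal electronic outcome for a 2-oxy diene and an ynone. The endgame is better than in the chosen plan, because one hydrogenolysis should take the benzylic ketone down to CH2 and remove the benzyl group.
- Against it here: A5 combines two functions that keep poorly, a 2-aryloxydiene (polymerisation, hydrolysis) and a terminal ynone (conjugate addition, isomerisation through its acidic benzylic CH2). The ring C–O–ring D ether must still be made beforehand by an intermolecular copper coupling. Intermolecular cycloaddition competes at any practical concentration. In a macrocyclic transition state the tether can override the electronic preference, and the meta mode would give a 19-membered isomer.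
- Comparison: in concept the two plans are equal, since both build an arene de novo and close the macrocycle in the same step, and both use a DDQ dehydrogenation. In mechanism the chosen plan has a single possible site of bond formation, whereas A4 depends on a regiochemical preference. Step count before the key step should be similar, and after it Alternative 2 is shorter.

Alternative 3: The ring A–O–ring B ether is traced back to an aryl ester by inserting CO between the oxygen and B1, giving the 21-membered macrolactone A7. Forward, zerovalent nickel from Ni(cod)2 and 1,2-bis(dicyclohexylphosphino)ethane would insert into the acyl–oxygen bond, extrude CO and reductively eliminate the O–B1 bond. The product is O-isopropyl pakyonol A6, which is identical with 29.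
- In its favour: all four benzene rings are bought. The large ring is first closed by macrolactonisation, one of the most dependable macrocyclisations. The ether-forming step is a unimolecular ring contraction and needs no high dilution. No ring has to be taken through redox changes. In step economy this alternative is probably better than the chosen plan, and the endgame after A6 is the same.
- Against it here: decarbonylative etherification works best with esters of electron-poor or azine carboxylic acids, whereas A7 is the hindered ester of an alkyl-substituted benzoic acid with an ortho-methoxy phenol. The step needs high temperature. Zerovalent nickel with an electron-rich bisphosphine can also insert into the aryl C–O bonds of the ethers that A7 and A6 contain. Slow CO extrusion from a large nickelacycle would open the way to ring-opened by-products.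
- Comparison: in structure Alternative 3 is simpler, because it involves no de novo ring. In mechanism the chosen plan rests on a polar substitution at a vinylogous acid chloride, which is more predictable than an organometallic ring contraction.

Key step: step 14

Remarks on the chemistry (assumptions):
- Racemates and diastereomer mixtures are drawn without stereodescriptors. No stereocentre survives step 16, and 30 is achiral.
- Phenoxides and enolates present in the flask are listed as the neutral compounds.
- 28 is written as the 1-aryloxycyclohexa-1,3-diene. Its double-bond isomer, should it form, gives the same arene.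
- The ring C hydroxyl that is free in 30 is carried as an isopropyl ether. The attacking ring C oxygen is masked first as a benzyl ether (lost in step 8) and later as a silyl ether (lost in step 14).

## Route

Step 1
Reactants: 1 3,4-dihydroxybenzaldehyde
Product: 2 4-(benzyloxy)-3-hydroxybenzaldehyde
Conditions: BnBr (1.0 equiv), NaHCO3, NaI (cat.), DMF, 40 °C
Reagents that add atoms: benzyl bromide, BrCc1ccccc1
Why: Williamson etherification under a weak base; the hydroxyl para to the formyl group is the more acidic and is the one deprotonated by hydrogen carbonate, so monobenzylation should occur there.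

Step 2
Reactants: 2 4-(benzyloxy)-3-hydroxybenzaldehyde
Product: 3 4-(benzyloxy)-3-isopropoxybenzaldehyde
Conditions: i-PrBr (excess), K2CO3, DMF, 70 °C
Reagents that add atoms: 2-bromopropane, CC(C)Br
Why: Williamson etherification of the remaining phenol; an excess of the secondary bromide offsets loss by elimination.

Step 3
Reactants: 3 4-(benzyloxy)-3-isopropoxybenzaldehyde
Product: 4 [4-(benzyloxy)-3-isopropoxyphenyl]methanol
Conditions: NaBH4, MeOH, 0 °C; dilute HCl quench
Reagents that add atoms: none
Why: Borohydride reduction of an aromatic aldehyde; both ethers are inert.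

Step 4
Reactants: 4 [4-(benzyloxy)-3-isopropoxyphenyl]methanol
Product: 5 [4-(benzyloxy)-3-isopropoxybenzyl]triphenylphosphonium bromide
Conditions: PPh3·HBr, MeCN, reflux
Reagents that add atoms: triphenylphosphine hydrobromide, [Br-].[PH+](c1ccccc1)(c1ccccc1)c1ccccc1
Why: The electron-rich benzylic alcohol ionises under the mild acid and the cation is captured by triphenylphosphine (SN1-type phosphonium salt formation), which saves a separate halogenation.

Step 5
Reactants: 6 isovanillin; 7 methyl (triphenylphosphoranylidene)acetate
Product: 8 methyl (E)-3-(3-hydroxy-4-methoxyphenyl)prop-2-enoate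
Conditions: toluene, 90 °C
Reagents that add atoms: none
Why: Wittig olefination with a stabilised ylide, expected to be E-selective and to tolerate the free phenol; it converts the ring A aldehyde before the second aldehyde enters, so the two never have to be told apart.

Step 6
Reactants: 8 methyl (E)-3-(3-hydroxy-4-methoxyphenyl)prop-2-enoate; 9 4-fluorobenzaldehyde
Product: 10 methyl (E)-3-[3-(4-formylphenoxy)-4-methoxyphenyl]prop-2-enoate
Conditions: K2CO3, DMF, 120 °C
Reagents that add atoms: none
Why: Nucleophilic aromatic substitution (addition–elimination through a Meisenheimer complex) of the fluoride activated by the para formyl group forms the ring A–O–ring B ether; phenoxide addition to the cinnamate is reversible and unproductive.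

Step 7
Reactants: 5 [4-(benzyloxy)-3-isopropoxybenzyl]triphenylphosphonium bromide; 10 methyl (E)-3-[3-(4-formylphenoxy)-4-methoxyphenyl]prop-2-enoate
Product: 12 methyl (E)-3-[3-[4-[2-[4-(benzyloxy)-3-isopropoxyphenyl]ethenyl]phenoxy]-4-methoxyphenyl]prop-2-enoate (E/Z mixture at the stilbene bond), via benzylidene phosphorane 11 (not isolated)
Conditions: K2CO3, 18-crown-6 (cat.), CH2Cl2, reflux
Reagents that add atoms: none
Why: Wittig olefination with a semi-stabilised ylide generated under solid–liquid phase transfer, mild enough for the methyl ester; the alkene geometry is irrelevant because the bond is saturated next.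

Step 8
Reactants: 12 methyl (E)-3-[3-[4-[2-[4-(benzyloxy)-3-isopropoxyphenyl]ethenyl]phenoxy]-4-methoxyphenyl]prop-2-enoate
Product: 13 methyl 3-[3-[4-[2-(4-hydroxy-3-isopropoxyphenyl)ethyl]phenoxy]-4-methoxyphenyl]propanoate
Conditions: H2 (1 atm), 10% Pd/C, EtOAc–MeOH, rt
Reagents that add atoms: none
Why: Catalytic hydrogenation saturates the stilbene and the cinnamate, and hydrogenolysis removes the benzyl ether in the same operation; isopropyl, methyl and diaryl ethers and the ester are inert.

Step 9
Reactants: 13 methyl 3-[3-[4-[2-(4-hydroxy-3-isopropoxyphenyl)ethyl]phenoxy]-4-methoxyphenyl]propanoate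
Product: 14 3-[3-[4-[2-(4-hydroxy-3-isopropoxyphenyl)ethyl]phenoxy]-4-methoxyphenyl]propanal
Conditions: i-Bu2AlH (2.2 equiv), CH2Cl2, −78 °C; MeOH, then aq. KNaC4H4O6
Reagents that add atoms: none
Why: Partial reduction of an ester; the first equivalent of hydride is consumed by the phenol, and the second gives an aluminium hemiacetal that is stable at −78 °C and collapses to the aldehyde only on work-up.

Step 10
Reactants: 14 3-[3-[4-[2-(4-hydroxy-3-isopropoxyphenyl)ethyl]phenoxy]-4-methoxyphenyl]propanal; 15 1-(triphenylphosphoranylidene)propan-2-one
Product: 16 (E)-6-[3-[4-[2-(4-hydroxy-3-isopropoxyphenyl)ethyl]phenoxy]-4-methoxyphenyl]hex-3-en-2-one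
Conditions: THF, 65 °C
Reagents that add atoms: none
Why: Wittig olefination with an acyl-stabilised ylide, expected to be E-selective; the ylide is too weakly basic to deprotonate the phenol or to enolise the aldehyde.

Step 11
Reactants: 16 (E)-6-[3-[4-[2-(4-hydroxy-3-isopropoxyphenyl)ethyl]phenoxy]-4-methoxyphenyl]hex-3-en-2-one; 17 dimethyl malonate
Product: 21 5-[2-[3-[4-[2-(4-hydroxy-3-isopropoxyphenyl)ethyl]phenoxy]-4-methoxyphenyl]ethyl]cyclohexane-1,3-dione, via Michael adduct 18 (not isolated), via cyclic diketo ester 19 (not isolated), via diketo acid 20 (not isolated)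
Conditions: NaOMe (3.5 equiv), MeOH, reflux; then 2 M aq. NaOH, reflux; then HCl to pH 2, 80 °C
Reagents that add atoms: none
Why: Michael addition of the malonate, intramolecular Claisen condensation of the methyl ketone onto one ester, saponification and decarboxylation of the vinylogous β-keto acid, the classical route to 5-substituted cyclohexane-1,3-diones. The phenol rides along as its phenoxide and costs one equivalent of base.

Step 12
Reactants: 21 5-[2-[3-[4-[2-(4-hydroxy-3-isopropoxyphenyl)ethyl]phenoxy]-4-methoxyphenyl]ethyl]cyclohexane-1,3-dione
Product: 23 5-[2-[3-[4-[2-[4-(tert-butyldimethylsilyloxy)-3-isopropoxyphenyl]ethyl]phenoxy]-4-methoxyphenyl]ethyl]cyclohexane-1,3-dione, via bis-silyl derivative 22 (not isolated)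
Conditions: TBSCl (2.5 equiv), imidazole, DMF, rt; then aq. citric acid, THF, rt
Reagents that add atoms: tert-butyldimethylsilyl chloride, CC(C)(C)[Si](C)(C)Cl
Why: Silylation of the phenol and of the dione enol; the vinylogous silyl ester of 22 is as labile as a silyl ester and is hydrolysed by dilute acid, whereas the aryl silyl ether stays.

Step 13
Reactants: 23 5-[2-[3-[4-[2-[4-(tert-butyldimethylsilyloxy)-3-isopropoxyphenyl]ethyl]phenoxy]-4-methoxyphenyl]ethyl]cyclohexane-1,3-dione
Product: 24 3-chloro-5-[2-[3-[4-[2-[4-(tert-butyldimethylsilyloxy)-3-isopropoxyphenyl]ethyl]phenoxy]-4-methoxyphenyl]ethyl]cyclohex-2-en-1-one (racemic)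
Conditions: (COCl)2 (1.2 equiv), DMF (cat.), CH2Cl2, 0 °C to rt
Reagents that add atoms: oxalyl chloride, ClC(=O)C(=O)Cl
Why: Conversion of a vinylogous acid into its vinylogous acid chloride through Vilsmeier-type activation of the enol oxygen and conjugate addition–elimination of chloride. The dione is symmetric, so only one chloroenone can form, and the masked phenol cannot be acylated.

Step 14
Reactants: 24 3-chloro-5-[2-[3-[4-[2-[4-(tert-butyldimethylsilyloxy)-3-isopropoxyphenyl]ethyl]phenoxy]-4-methoxyphenyl]ethyl]cyclohex-2-en-1-one
Product: 26 macrocyclic 3-aryloxycyclohex-2-en-1-one (O-isopropyl; racemic; ring D as cyclohexenone with the ring C oxygen on C3 and the bridge to ring A on C5), via seco chloroenone phenol 25 (not isolated)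
Conditions: CsF (5 equiv), 4 Å MS, DMF, 60 °C, syringe-pump addition of 24 over 12 h (final ca. 2 mM)
Reagents that add atoms: none
Why: Fluoride cleaves the aryl silyl ether of 24 and frees the caesium phenoxide of 25 only under dilution; the phenoxide oxygen adds to C3 of the 3-chlorocyclohex-2-enone, the β-carbon of a vinylogous acid chloride, and the resulting enolate expels chloride and restores the enone (addition–elimination, vinylogous acyl substitution). The closest known reaction type is the base- or fluoride-mediated preparation of 3-aryloxycyclohex-2-enones from phenols and 3-halocyclohex-2-enones, run here intramolecularly. The 20-membered ring closes in the 20-exo-trig mode, because the attacked C3=C2 double bond lies outside the ring that forms (the oxygen, C3, C4 and C5 of ring D are ring members). No stereocentre is created: C5 of ring D is already present and racemic, and it is erased in step 16. Site selectivity rests on the substrate, which holds a single latent phenoxide (the other ring C oxygen is isopropylated) and a single electrophilic β-carbon, while attack at the carbonyl carbon is reversible and unproductive. Ring closure is favoured over chain growth by the slow addition, which keeps the stationary concentration of 25 low, and by the activated, unhindered electrophile, which lets the reaction run at 60 °C. The sieves exclude water, which would otherwise hydrolyse the chloroenone back to the dione.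

Step 15
Reactants: 26 macrocyclic 3-aryloxycyclohex-2-en-1-one
Product: 27 macrocyclic 3-aryloxycyclohex-2-en-1-ol (O-isopropyl; diastereomer mixture)
Conditions: i-Bu2AlH (1.3 equiv), CH2Cl2, −78 °C; aq. KNaC4H4O6; used at once
Reagents that add atoms: none
Why: 1,2-Reduction of a vinylogous ester by an aluminium hydride, the first half of a Stork–Danheiser sequence but stopped at the allylic alcohol. An aprotic solvent and a basic work-up are chosen so that the alcohol cannot ionise and lose the ring C oxygen; the new carbinol centre is uncontrolled and is removed in the next step.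

Step 16
Reactants: 27 macrocyclic 3-aryloxycyclohex-2-en-1-ol
Product: 29 O-isopropyl pakyonol, via dienol ether 28 (not isolated)
Conditions: Ph2S[OC(CF3)2Ph]2 (1.3 equiv), CH2Cl2, 0 °C; then DDQ (1.2 equiv), 0 °C to rt
Reagents that add atoms: none
Why: The sulfurane dehydrates the allylic alcohol under anhydrous, non-acidic conditions (alkoxysulfonium formation, then elimination) to the aryloxycyclohexadiene 28. DDQ then removes hydride and a proton from the two remaining sp3 carbons (dehydrogenative aromatisation), which is fast for a cyclohexadiene at room temperature and should leave the benzylic bridges alone. Either double-bond isomer of the diene gives the same arene, and the last stereocentre disappears.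

Step 17
Reactants: 29 O-isopropyl pakyonol
Product: 30 pakyonol
Conditions: BCl3 (3 equiv), CH2Cl2, −78 to 0 °C; MeOH, H2O
Reagents that add atoms: none
Why: Lewis acid cleavage of an aryl isopropyl ether; the boron-complexed ether loses the secondary alkyl group as 2-chloropropane far more readily than a methyl group, so the ring A methyl ether and both diaryl ethers should remain.

## Compound list

1 | 3,4-dihydroxybenzaldehyde | O=Cc1ccc(O)c(O)c1 | starting material
2 | 4-(benzyloxy)-3-hydroxybenzaldehyde | O=Cc1ccc(OCc2ccccc2)c(O)c1 | intermediate
3 | 4-(benzyloxy)-3-isopropoxybenzaldehyde | O=Cc1ccc(OCc2ccccc2)c(OC(C)C)c1 | intermediate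
4 | [4-(benzyloxy)-3-isopropoxyphenyl]methanol | OCc1ccc(OCc2ccccc2)c(OC(C)C)c1 | intermediate
5 | [4-(benzyloxy)-3-isopropoxybenzyl]triphenylphosphonium bromide | [Br-].CC(C)Oc1cc(C[P+](c2ccccc2)(c2ccccc2)c2ccccc2)ccc1OCc1ccccc1 | intermediate
6 | isovanillin (3-hydroxy-4-methoxybenzaldehyde) | COc1ccc(C=O)cc1O | starting material
7 | methyl (triphenylphosphoranylidene)acetate | COC(=O)C=P(c1ccccc1)(c1ccccc1)c1ccccc1 | starting material
8 | methyl (E)-3-(3-hydroxy-4-methoxyphenyl)prop-2-enoate | COC(=O)/C=C/c1ccc(OC)c(O)c1 | intermediate
9 | 4-fluorobenzaldehyde | O=Cc1ccc(F)cc1 | starting material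
10 | methyl (E)-3-[3-(4-formylphenoxy)-4-methoxyphenyl]prop-2-enoate | COC(=O)/C=C/c1ccc(OC)c(Oc2ccc(C=O)cc2)c1 | intermediate
11 | [4-(benzyloxy)-3-isopropoxybenzylidene]triphenylphosphorane | CC(C)Oc1cc(C=P(c2ccccc2)(c2ccccc2)c2ccccc2)ccc1OCc1ccccc1 | intermediate
12 | methyl (E)-3-[3-[4-[2-[4-(benzyloxy)-3-isopropoxyphenyl]ethenyl]phenoxy]-4-methoxyphenyl]prop-2-enoate (E/Z mixture at the stilbene bond) | COC(=O)/C=C/c1ccc(OC)c(Oc2ccc(C=Cc3ccc(OCc4ccccc4)c(OC(C)C)c3)cc2)c1 | intermediate
13 | methyl 3-[3-[4-[2-(4-hydroxy-3-isopropoxyphenyl)ethyl]phenoxy]-4-methoxyphenyl]propanoate | COC(=O)CCc1ccc(OC)c(Oc2ccc(CCc3ccc(O)c(OC(C)C)c3)cc2)c1 | intermediate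
14 | 3-[3-[4-[2-(4-hydroxy-3-isopropoxyphenyl)ethyl]phenoxy]-4-methoxyphenyl]propanal | O=CCCc1ccc(OC)c(Oc2ccc(CCc3ccc(O)c(OC(C)C)c3)cc2)c1 | intermediate
15 | 1-(triphenylphosphoranylidene)propan-2-one | CC(=O)C=P(c1ccccc1)(c1ccccc1)c1ccccc1 | starting material
16 | (E)-6-[3-[4-[2-(4-hydroxy-3-isopropoxyphenyl)ethyl]phenoxy]-4-methoxyphenyl]hex-3-en-2-one | CC(=O)/C=C/CCc1ccc(OC)c(Oc2ccc(CCc3ccc(O)c(OC(C)C)c3)cc2)c1 | intermediate
17 | dimethyl malonate | COC(=O)CC(=O)OC | starting material
18 | dimethyl 2-[1-[3-[4-[2-(4-hydroxy-3-isopropoxyphenyl)ethyl]phenoxy]-4-methoxyphenyl]-5-oxohexan-3-yl]propanedioate (racemic) | COC(=O)C(C(=O)OC)C(CCc1ccc(OC)c(Oc2ccc(CCc3ccc(O)c(OC(C)C)c3)cc2)c1)CC(C)=O | intermediate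
19 | methyl 6-[2-[3-[4-[2-(4-hydroxy-3-isopropoxyphenyl)ethyl]phenoxy]-4-methoxyphenyl]ethyl]-2,4-dioxocyclohexane-1-carboxylate (racemic diastereomers) | COC(=O)C1C(=O)CC(=O)CC1CCc1ccc(OC)c(Oc2ccc(CCc3ccc(O)c(OC(C)C)c3)cc2)c1 | intermediate
20 | 6-[2-[3-[4-[2-(4-hydroxy-3-isopropoxyphenyl)ethyl]phenoxy]-4-methoxyphenyl]ethyl]-2,4-dioxocyclohexane-1-carboxylic acid (racemic diastereomers) | OC(=O)C1C(=O)CC(=O)CC1CCc1ccc(OC)c(Oc2ccc(CCc3ccc(O)c(OC(C)C)c3)cc2)c1 | intermediate
21 | 5-[2-[3-[4-[2-(4-hydroxy-3-isopropoxyphenyl)ethyl]phenoxy]-4-methoxyphenyl]ethyl]cyclohexane-1,3-dione | O=C1CC(=O)CC(CCc2ccc(OC)c(Oc3ccc(CCc4ccc(O)c(OC(C)C)c4)cc3)c2)C1 | intermediate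
22 | 3-(tert-butyldimethylsilyloxy)-5-[2-[3-[4-[2-[4-(tert-butyldimethylsilyloxy)-3-isopropoxyphenyl]ethyl]phenoxy]-4-methoxyphenyl]ethyl]cyclohex-2-en-1-one (racemic) | CC(C)Oc1cc(CCc2ccc(Oc3cc(CCC4CC(=O)C=C(O[Si](C)(C)C(C)(C)C)C4)ccc3OC)cc2)ccc1O[Si](C)(C)C(C)(C)C | intermediate
23 | 5-[2-[3-[4-[2-[4-(tert-butyldimethylsilyloxy)-3-isopropoxyphenyl]ethyl]phenoxy]-4-methoxyphenyl]ethyl]cyclohexane-1,3-dione | O=C1CC(=O)CC(CCc2ccc(OC)c(Oc3ccc(CCc4ccc(O[Si](C)(C)C(C)(C)C)c(OC(C)C)c4)cc3)c2)C1 | intermediate
24 | 3-chloro-5-[2-[3-[4-[2-[4-(tert-butyldimethylsilyloxy)-3-isopropoxyphenyl]ethyl]phenoxy]-4-methoxyphenyl]ethyl]cyclohex-2-en-1-one (racemic) | O=C1C=C(Cl)CC(CCc2ccc(OC)c(Oc3ccc(CCc4ccc(O[Si](C)(C)C(C)(C)C)c(OC(C)C)c4)cc3)c2)C1 | intermediate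
25 | 3-chloro-5-[2-[3-[4-[2-(4-hydroxy-3-isopropoxyphenyl)ethyl]phenoxy]-4-methoxyphenyl]ethyl]cyclohex-2-en-1-one (seco chloroenone phenol; racemic) | O=C1C=C(Cl)CC(CCc2ccc(OC)c(Oc3ccc(CCc4ccc(O)c(OC(C)C)c4)cc3)c2)C1 | intermediate
26 | macrocyclic 3-aryloxycyclohex-2-en-1-one (O-isopropyl; racemic) | COc1ccc2cc1Oc1ccc(cc1)CCc1ccc(c(OC(C)C)c1)OC1=CC(=O)CC(C1)CC2 | intermediate
27 | macrocyclic 3-aryloxycyclohex-2-en-1-ol (O-isopropyl; diastereomer mixture) | COc1ccc2cc1Oc1ccc(cc1)CCc1ccc(c(OC(C)C)c1)OC1=CC(O)CC(C1)CC2 | intermediate
28 | macrocyclic 1-aryloxycyclohexa-1,3-diene (O-isopropyl; racemic) | COc1ccc2cc1Oc1ccc(cc1)CCc1ccc(c(OC(C)C)c1)OC1=CC=CC(C1)CC2 | intermediate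
29 | O-isopropyl pakyonol | COc1ccc2cc1Oc1ccc(cc1)CCc1ccc(c(OC(C)C)c1)Oc1cccc(c1)CC2 | intermediate
30 | pakyonol | COc1ccc2cc1Oc1ccc(cc1)CCc1ccc(c(O)c1)Oc1cccc(c1)CC2 | target

## Step count and least certain steps

Total: 17 steps. Longest linear sequence: 15 steps (from 1 through steps 1–4 and 7–17). The ring A–ring B branch from 6 to 10 is 2 steps.

Step 14 (key step). The most likely failure is chain growth: the phenoxide of one molecule substitutes the chloroenone of another faster than the ring closes. Hydrolysis of the chloroenone by traces of water under basic fluoride is the second risk. The fallback aromatises ring D before closure and makes the ether bond by metal catalysis. It sets out from 24 and comes back at 29.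
- Reduction of 24 with i-Bu2AlH (CH2Cl2, −78 °C) should give the 3-chlorocyclohex-2-enol F1.
- Dehydration with Ph2S[OC(CF3)2Ph]2 should give the chlorocyclohexadiene F2, and DDQ in the same flask the silylated meta-alkyl aryl chloride F3.
- Bu4NF in THF frees the aryl chloride phenol F4.
- A palladium-catalysed intramolecular C–O coupling of the aryl chloride with the phenol (Pd(OAc)2, 2-di-tert-butylphosphino-2',4',6'-triisopropylbiphenyl, K3PO4, toluene, 100 °C, slow addition) then closes the ring to 29.

Step 16. The activated alcohol can ionise in the presence of adventitious water, which leads to transposition with expulsion of the ring C phenoxide and so to ring opening. Oxidation by DDQ at a benzylic carbon of the electron-rich rings is the second risk. The fallback replaces the cationic dehydration by a metal-mediated elimination. It sets out from 27 and comes back at 28. Acetylation (Ac2O, pyridine, 4-dimethylaminopyridine) gives the allylic acetate F5. Pd(PPh3)4 with Et3N in THF at 60 °C should ionise it to a π-allyl complex that undergoes β-hydride elimination to the diene 28, which is then dehydrogenated with DDQ as in the route.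

Step 15. Hydride may be delivered in the conjugate sense, with loss of the aryloxy group, or the product may ionise during work-up. The fallback avoids the reduction and removes the oxygen as a triflate. It sets out from 26 and comes back at 29.
- Kinetic deprotonation at the α' carbon (LiN(i-Pr)2, THF, −78 °C) and trapping with N-phenylbis(trifluoromethanesulfonimide) should give the cross-conjugated dienyl triflate F6.
- DDQ aromatises it to the aryl triflate F7.
- Pd(OAc)2, 1,1'-bis(diphenylphosphino)ferrocene, Et3N and HCO2H in DMF at 70 °C reduce the triflate to 29.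

Step 9. Over-reduction to the primary alcohol is the likely failure, because the aluminium phenoxide formed first makes the mixture heterogeneous and the hemiacetal may collapse before the quench. The fallback fixes the aldehyde oxidation level through a chelated intermediate. It sets out from 13 and comes back at 14. MeNH(OMe)·HCl with i-PrMgCl (THF, −20 to 0 °C) converts the ester into the N-methoxy-N-methylamide F8, and LiAlH4 (THF, −78 to 0 °C) reduces it to 14.

Step 11. Under methoxide the enone can enolise at its γ-methylene, so that deconjugation and self-condensation compete with the Michael addition. The fallback reverses the roles of donor and acceptor. It sets out from 14 and comes back at 19. Olefination of 14 with 7 gives the methyl (E)-enoate F9. Methyl acetoacetate with NaOMe in MeOH adds to it to give the Michael adduct F10, which closes by Claisen condensation to 19. Hydrolysis and decarboxylation follow as in the route.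

## Further compounds

F1 | step 14 | 3-chloro-5-[2-[3-[4-[2-[4-(tert-butyldimethylsilyloxy)-3-isopropoxyphenyl]ethyl]phenoxy]-4-methoxyphenyl]ethyl]cyclohex-2-en-1-ol (diastereomer mixture) | OC1C=C(Cl)CC(CCc2ccc(OC)c(Oc3ccc(CCc4ccc(O[Si](C)(C)C(C)(C)C)c(OC(C)C)c4)cc3)c2)C1
F2 | step 14 | 1-chloro-5-[2-[3-[4-[2-[4-(tert-butyldimethylsilyloxy)-3-isopropoxyphenyl]ethyl]phenoxy]-4-methoxyphenyl]ethyl]cyclohexa-1,3-diene (racemic) | ClC1=CC=CC(CCc2ccc(OC)c(Oc3ccc(CCc4ccc(O[Si](C)(C)C(C)(C)C)c(OC(C)C)c4)cc3)c2)C1
F3 | step 14 | tert-butyl[4-[2-[4-[5-[2-(3-chlorophenyl)ethyl]-2-methoxyphenoxy]phenyl]ethyl]-2-isopropoxyphenoxy]dimethylsilane | Clc1cccc(CCc2ccc(OC)c(Oc3ccc(CCc4ccc(O[Si](C)(C)C(C)(C)C)c(OC(C)C)c4)cc3)c2)c1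
F4 | step 14 | 4-[2-[4-[5-[2-(3-chlorophenyl)ethyl]-2-methoxyphenoxy]phenyl]ethyl]-2-isopropoxyphenol | Clc1cccc(CCc2ccc(OC)c(Oc3ccc(CCc4ccc(O)c(OC(C)C)c4)cc3)c2)c1
F5 | step 16 | acetate of the macrocyclic 3-aryloxycyclohex-2-en-1-ol 27 (diastereomer mixture) | COc1ccc2cc1Oc1ccc(cc1)CCc1ccc(c(OC(C)C)c1)OC1=CC(OC(C)=O)CC(C1)CC2
F6 | step 15 | macrocyclic 3-aryloxycyclohexa-1,3-dien-1-yl trifluoromethanesulfonate (racemic) | COc1ccc2cc1Oc1ccc(cc1)CCc1ccc(c(OC(C)C)c1)OC1=CC(OS(=O)(=O)C(F)(F)F)=CC(C1)CC2
F7 | step 15 | O-isopropyl pakyonol carrying a trifluoromethanesulfonyloxy group on D5 | COc1ccc2cc1Oc1ccc(cc1)CCc1ccc(c(OC(C)C)c1)Oc1cc(OS(=O)(=O)C(F)(F)F)cc(c1)CC2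
F8 | step 9 | 3-[3-[4-[2-(4-hydroxy-3-isopropoxyphenyl)ethyl]phenoxy]-4-methoxyphenyl]-N-methoxy-N-methylpropanamide | CON(C)C(=O)CCc1ccc(OC)c(Oc2ccc(CCc3ccc(O)c(OC(C)C)c3)cc2)c1
F9 | step 11 | methyl (E)-5-[3-[4-[2-(4-hydroxy-3-isopropoxyphenyl)ethyl]phenoxy]-4-methoxyphenyl]pent-2-enoate | COC(=O)/C=C/CCc1ccc(OC)c(Oc2ccc(CCc3ccc(O)c(OC(C)C)c3)cc2)c1
F10 | step 11 | dimethyl 2-acetyl-3-[2-[3-[4-[2-(4-hydroxy-3-isopropoxyphenyl)ethyl]phenoxy]-4-methoxyphenyl]ethyl]pentanedioate (diastereomer mixture) | COC(=O)CC(CCc1ccc(OC)c(Oc2ccc(CCc3ccc(O)c(OC(C)C)c3)cc2)c1)C(C(C)=O)C(=O)OC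
A1 | alternative 1 | 4-[2-(3-bromophenyl)ethyl]-6-[4-[2-[3-(benzyloxy)-4-(tert-butyldimethylsilyloxy)phenyl]ethyl]phenoxy]cyclohex-2-en-1-one (racemic diastereomers) | O=C1C=CC(CCc2cccc(Br)c2)CC1Oc1ccc(CCc2ccc(O[Si](C)(C)C(C)(C)C)c(OCc3ccccc3)c2)cc1
A2 | alternative 1 | 4-(3-bromophenyl)butanal | O=CCCCc1cccc(Br)c1
A3 | alternative 1 | 3-[4-[2-[3-(benzyloxy)-4-(tert-butyldimethylsilyloxy)phenyl]ethyl]phenoxy]but-3-en-2-one | CC(=O)C(=C)Oc1ccc(CCc2ccc(O[Si](C)(C)C(C)(C)C)c(OCc3ccccc3)c2)cc1
A4 | alternative 2 | macrocyclic aryl ketone (O-benzyl pakyonol with a carbonyl on the bridge carbon attached to ring B) | COc1ccc2cc1Oc1ccc(cc1)C(=O)Cc1ccc(c(OCc3ccccc3)c1)Oc1cccc(c1)CC2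
A5 | alternative 2 | 1-[3-(benzyloxy)-4-[3-[2-[3-(buta-1,3-dien-2-yloxy)-4-methoxyphenyl]ethyl]phenoxy]phenyl]but-3-yn-2-one | C=CC(=C)Oc1cc(CCc2cccc(Oc3ccc(CC(=O)C#C)cc3OCc3ccccc3)c2)ccc1OC
A6 | alternative 3 | O-isopropyl pakyonol (identical with 29) | COc1ccc2cc1Oc1ccc(cc1)CCc1ccc(c(OC(C)C)c1)Oc1cccc(c1)CC2
A7 | alternative 3 | 21-membered macrolactone (aryl ester between the ring A oxygen and a carboxyl group on B1; O-isopropyl) | COc1ccc2cc1OC(=O)c1ccc(cc1)CCc1ccc(c(OC(C)C)c1)Oc1cccc(c1)CC2
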